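A direct plan would build the furan ring first: furan Diels–Alder cycloaddition, glycol cleavage and reduction to the meso dihydrofuran diol A1, enzymatic desymmetrisation, epoxidation, then acid-mediated attack of a (Z)-enoate ester on the oxirane to close the pyranone ring of hydroxy lactone A2.
The C8 arm would then be cut down to the vinyl lactone A3 and joined to the allylic benzoate A4 by cross-metathesis.
Its weak steps would be:
(1) the lactonisation by oxirane opening, which would leave the C6 carbinol of A2 with the wrong configuration, so that C6 would have to be corrected by oxidation and hydride reduction between two epimerisable centres;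
(2) the linear run-up of some sixteen steps, with three oxidations and four protecting-group operations, to A3, a ten-carbon lactone that carries none of the side chain;
(3) the late cross-metathesis of two hindered, oxygen-flanked terminal alkenes on the finished enoate core, with the multi-step fragment A4 in excess and a desilylation still to follow beside a benzoate that can migrate.

**Retrosynthetic overview**
- Key disconnection: the O4–C7 bond of the furan ring (O4, C4, C5, C6, C7), made last. C7 is an allylic ether carbon flanked by the C6 carbinol and the (E)-C8=C9 alkene, the retron of a trans-C6,C7 vinyl oxirane opened by O4 with net retention through a palladium allyl complex.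
- Ring order: the pyranone ring (O5, C1–C5) closes first by acrylate ring-closing metathesis (C2=C3), the furan ring last. C6=C7 comes from a cross-metathesis of two chiral-pool pieces.
- Stereocentres: C4/C5 from (3R,4R)-hexa-1,5-diene-3,4-diol. C10/C11, the (E)-C8=C9 alkene and the C10-benzoate/C11-hydroxyl pattern from a Perlin reaction of 3,4-di-O-benzoyl-6-deoxy-D-glucal. C6 by matched Sharpless epoxidation. C7 by the key step.
- Weak steps avoided: C6 is set once and never corrected, benzoate and hydroxyl are never told apart by protecting groups, and no metathesis runs on the finished core. The route has 13 steps.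

Key step: step 13

Remark on numbering: C1 (lactone carbonyl) to C12 (methyl) along the chain; O4 bridges C4 and C7, O5 is the lactone oxygen, C6 carries the free ring hydroxyl, C10 the benzoate, C11 the side-chain hydroxyl. Compounds 1 and 8 are taken as commercial.

Step 1
Reactants: 1 D-glucal
Product: 2 6-O-(4-methylbenzenesulfonyl)-D-glucal
Conditions: TsCl (1.05 equiv), pyridine, −20 → 0 °C
Reagents that add atoms: 4-methylbenzenesulfonyl chloride, Cc1ccc(cc1)S(=O)(=O)Cl
Why: Selective sulfonylation of the primary hydroxyl (steric differentiation from the two secondary hydroxyls at low temperature) should activate C6 for deoxygenation.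

Step 2
Reactants: 2 6-O-(4-methylbenzenesulfonyl)-D-glucal
Product: 3 6-deoxy-D-glucal
Conditions: LiAlH4, THF, 0 °C → reflux
Reagents that add atoms: none
Why: Hydride displacement of the primary sulfonate (SN2 reduction) should give the methyl group, the future C12, without touching the enol ether or the two carbinol centres.

Step 3
Reactants: 3 6-deoxy-D-glucal
Product: 4 3,4-di-O-benzoyl-6-deoxy-D-glucal
Conditions: BzCl (2.4 equiv), pyridine, DMAP (cat.), CH2Cl2, 0 °C → rt
Reagents that add atoms: benzoyl chloride, O=C(Cl)c1ccccc1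
Why: Pyridine-mediated acylation of both secondary hydroxyls; the benzoate on sugar O4 is the one that stays on the future C10, the one on sugar O3 is the leaving group of the next step.

Step 4
Reactants: 4 3,4-di-O-benzoyl-6-deoxy-D-glucal
Product: 5 (2E,4S,5R)-4-(benzoyloxy)-5-hydroxyhex-2-enal
Conditions: HgSO4 (2 mol %), H2SO4 (5 mM in H2O), 1,4-dioxane, rt
Reagents that add atoms: water, O
Why: Perlin reaction: oxymercuration of the enol ether, opening of the lactol and elimination of the sugar C3 benzoate with release of HgSO4 should give the (E)-enal (C7–C9), in which the ring oxygen has become the free C11 hydroxyl and the surviving benzoate sits on C10, both centres being C4 and C5 of D-glucose and untouched.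

Step 5
Reactants: 5 (2E,4S,5R)-4-(benzoyloxy)-5-hydroxyhex-2-enal
Product: 6 (2E,4S,5R)-4-(benzoyloxy)-5-[(triethylsilyl)oxy]hex-2-enal
Conditions: Et3SiOTf, 2,6-lutidine, CH2Cl2, −78 °C
Reagents that add atoms: triethylsilyl trifluoromethanesulfonate, CC[Si](CC)(CC)OS(=O)(=O)C(F)(F)F
Why: Silylation with the silyl triflate and a hindered base at −78 °C should cap the C11 hydroxyl before the neighbouring benzoate can migrate, and masks it for the metathesis, epoxidation and acylation steps.

Step 6
Reactants: 6 (2E,4S,5R)-4-(benzoyloxy)-5-[(triethylsilyl)oxy]hex-2-enal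
Product: 7 (3E,5S,6R)-6-[(triethylsilyl)oxy]hepta-1,3-dien-5-yl benzoate
Conditions: Ph3PCH3Br, KN(SiMe3)2, THF, 0 °C; then 6, −78 → 0 °C
Reagents that add atoms: methyltriphenylphosphonium bromide, C[P+](c1ccccc1)(c1ccccc1)c1ccccc1.[Br-]
Why: Wittig methylenation; at low temperature the non-stabilised ylide should add to the aldehyde much faster than it attacks the benzoate or removes the γ-proton, giving the terminal (E)-diene whose inner CH is the future C7.

Step 7
Reactants: 8 (3R,4R)-hexa-1,5-diene-3,4-diol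
Product: 9 (3R,4R)-4-[(triethylsilyl)oxy]hexa-1,5-dien-3-ol
Conditions: NaH (1.0 equiv), THF, 0 °C; then Et3SiCl (1.0 equiv)
Reagents that add atoms: chlorotriethylsilane, CC[Si](CC)(CC)Cl
Why: Monosilylation through the monosodium alkoxide; the two hydroxyls are homotopic (C2 axis), so only one mono ether can form and no stereocentre is touched.

Step 8
Reactants: 9 (3R,4R)-4-[(triethylsilyl)oxy]hexa-1,5-dien-3-ol (3 equiv); 7 (3E,5S,6R)-6-[(triethylsilyl)oxy]hepta-1,3-dien-5-yl benzoate
Product: 10 (3R,4R,5E,7E,9S,10R)-4-hydroxy-3,10-bis[(triethylsilyl)oxy]undeca-1,5,7-trien-9-yl benzoate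
Conditions: second-generation Hoveyda–Grubbs catalyst RuCl2(H2IMes)(=CH-C6H4-2-OiPr) (5 mol %), CH2Cl2, 40 °C
Reagents that add atoms: none
Why: Olefin cross-metathesis; the vinyl group beside the free allylic hydroxyl of 9 should react in preference to the one flanked by the silyl ether, and the terminal alkene of 7 in preference to its internal, benzoate-flanked one, giving the (E)-C6=C7 bond under thermodynamic control with loss of ethene.

Step 9
Reactants: 10 (3R,4R,5E,7E,9S,10R)-4-hydroxy-3,10-bis[(triethylsilyl)oxy]undeca-1,5,7-trien-9-yl benzoate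
Product: 11 (1E,3S,4R)-1-{(2S,3S)-3-[(1R,2R)-1-hydroxy-2-[(triethylsilyl)oxy]but-3-en-1-yl]oxiran-2-yl}-4-[(triethylsilyl)oxy]pent-1-en-3-yl benzoate
Conditions: Ti(OiPr)4 (20 mol %), L-(+)-diisopropyl tartrate (24 mol %), tBuOOH (in decane), 4 Å molecular sieves, CH2Cl2, −20 °C
Reagents that add atoms: tert-butyl hydroperoxide, CC(C)(C)OO
Why: Sharpless asymmetric epoxidation of a secondary (E)-allylic alcohol in the matched sense: with the L-(+)-tartrate the (5R)-carbinol is of the fast-reacting type and oxygen is delivered to C6=C7 to give the erythro (C5/C6 anti) trans-oxirane, while the terminal vinyl group (only homoallylic to the hydroxyl and monosubstituted) and the C8=C9 alkene (remote from the hydroxyl) should stay intact.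

Step 10
Reactants: 11 epoxy alcohol
Product: 12 (1R,2R)-1-{(2R,3S)-3-[(1E,3S,4R)-3-(benzoyloxy)-4-[(triethylsilyl)oxy]pent-1-en-1-yl]oxiran-2-yl}-2-[(triethylsilyl)oxy]but-3-en-1-yl prop-2-enoate
Conditions: acryloyl chloride, iPr2NEt, CH2Cl2, −40 → 0 °C
Reagents that add atoms: acryloyl chloride, C=CC(=O)Cl
Why: Amine-mediated acylation of the only free hydroxyl places the three lactone carbons C1–C3 on O5.

Step 11
Reactants: 12 epoxy acrylate
Product: 13 (5R,6R)-6-{(2R,3S)-3-[(1E,3S,4R)-3-(benzoyloxy)-4-[(triethylsilyl)oxy]pent-1-en-1-yl]oxiran-2-yl}-5-[(triethylsilyl)oxy]-5,6-dihydro-2H-pyran-2-one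
Conditions: second-generation Grubbs catalyst RuCl2(H2IMes)(PCy3)(=CHPh) (5 mol %), CH2Cl2 (2 mM), 40 °C
Reagents that add atoms: none
Why: Ring-closing metathesis of the acrylate with the terminal C3 vinyl group closes the pyranone ring (C2=C3, cis by ring size), while the internal C8=C9 alkene and the oxirane should not engage.

Step 12
Reactants: 13 bis-silyl epoxy pyranone
Product: 14 (5R,6S)-6-{(2R,3S)-3-[(1E,3S,4R)-3-(benzoyloxy)-4-hydroxypent-1-en-1-yl]oxiran-2-yl}-5-hydroxy-5,6-dihydro-2H-pyran-2-one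
Conditions: Bu4NF, AcOH (1:1), THF, 0 °C; crude product used at once
Reagents that add atoms: none
Why: Buffered fluoride desilylation frees O4 and O11; acetic acid keeps the medium from turning basic (no benzoate shift from O10 to O11, no acyl transfer at the lactone) yet should be too weak an acid to open the vinyl oxirane.

Step 13
Reactants: 14 epoxy pyranone diol
Product: 15 (1E,3S,4R)-4-hydroxy-1-[(2S,3R,3aR,7aR)-3-hydroxy-5-oxo-2,3,3a,7a-tetrahydro-5H-furo[3,2-b]pyran-2-yl]pent-1-en-3-yl benzoate (CNP0140142.1)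
Conditions: Pd(PPh3)4 (5 mol %), THF, 0 °C → rt
Reagents that add atoms: none
Why: Zerovalent palladium should ionise the vinyl oxirane with inversion at C7 (attack on C8=C9 anti to the C7–O bond) to a zwitterionic η3-allyl complex (C7–C9) that carries the C6 alkoxide; proton transfer from the neighbouring O4–H and attack of O4 on C7 anti to the metal then close the furan ring and release the catalyst. The closest known reaction type is the Tsuji–Trost cyclisation of hydroxy vinyl epoxides to 2-alkenyl-3-hydroxy cyclic ethers, which runs with net retention. The furan ring (O4, C4, C5, C6, C7) closes by 5-exo attack on the allyl terminus; a direct, acid-promoted opening of the same oxirane would be 5-endo and invertive and would give the C7 epimer, which is why the metal is used with the (E)-derived oxirane. C7 is set by double inversion, so O4 takes the place of the oxirane oxygen and the alkenyl group ends cis to the C6 hydroxyl, to O5 and to the C4 arm; C6 keeps the configuration from step 9, and C8=C9 stays (E) because the syn,syn-allyl complex forms from the (E)-alkene. The step needs attack at C7 over C9 (five- against seven-membered ring), ionisation of the oxirane over the C10 benzoate (ring strain, 0 °C), O4 over O11 as nucleophile (ring size), and etherification over conjugate addition of the alkoxide to C3; the cis relationship of O4–H and the side chain on the pyranone, inherited from diol 8, holds O4 next to C7. The step is an isomerisation and gives the target with no protecting group left to remove.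

**Compound list**
1 | D-glucal, (2R,3S,4R)-2-(hydroxymethyl)-3,4-dihydro-2H-pyran-3,4-diol | OC[C@H]1OC=C[C@@H](O)[C@@H]1O | starting material
2 | 6-O-(4-methylbenzenesulfonyl)-D-glucal | Cc1ccc(cc1)S(=O)(=O)OC[C@H]1OC=C[C@@H](O)[C@@H]1O | intermediate
3 | 6-deoxy-D-glucal, (2R,3S,4R)-2-methyl-3,4-dihydro-2H-pyran-3,4-diol | C[C@H]1OC=C[C@@H](O)[C@@H]1O | intermediate
4 | 3,4-di-O-benzoyl-6-deoxy-D-glucal | C[C@H]1OC=C[C@@H](OC(=O)c2ccccc2)[C@@H]1OC(=O)c1ccccc1 | intermediate
5 | (2E,4S,5R)-4-(benzoyloxy)-5-hydroxyhex-2-enal | C[C@@H](O)[C@H](/C=C/C=O)OC(=O)c1ccccc1 | intermediate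
6 | (2E,4S,5R)-4-(benzoyloxy)-5-[(triethylsilyl)oxy]hex-2-enal | C[C@@H](O[Si](CC)(CC)CC)[C@H](/C=C/C=O)OC(=O)c1ccccc1 | intermediate
7 | (3E,5S,6R)-6-[(triethylsilyl)oxy]hepta-1,3-dien-5-yl benzoate | C[C@@H](O[Si](CC)(CC)CC)[C@H](/C=C/C=C)OC(=O)c1ccccc1 | intermediate
8 | (3R,4R)-hexa-1,5-diene-3,4-diol | C=C[C@@H](O)[C@H](O)C=C | starting material
9 | (3R,4R)-4-[(triethylsilyl)oxy]hexa-1,5-dien-3-ol | C=C[C@@H](O)[C@H](O[Si](CC)(CC)CC)C=C | intermediate
10 | (3R,4R,5E,7E,9S,10R)-4-hydroxy-3,10-bis[(triethylsilyl)oxy]undeca-1,5,7-trien-9-yl benzoate | C=C[C@@H](O[Si](CC)(CC)CC)[C@H](O)/C=C/C=C/[C@H](OC(=O)c1ccccc1)[C@@H](C)O[Si](CC)(CC)CC | intermediate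
11 | (1E,3S,4R)-1-{(2S,3S)-3-[(1R,2R)-1-hydroxy-2-[(triethylsilyl)oxy]but-3-en-1-yl]oxiran-2-yl}-4-[(triethylsilyl)oxy]pent-1-en-3-yl benzoate (trans-oxirane, C5/C6 anti) | C=C[C@@H](O[Si](CC)(CC)CC)[C@H](O)[C@@H]1O[C@H]1/C=C/[C@H](OC(=O)c2ccccc2)[C@@H](C)O[Si](CC)(CC)CC | intermediate
12 | (1R,2R)-1-{(2R,3S)-3-[(1E,3S,4R)-3-(benzoyloxy)-4-[(triethylsilyl)oxy]pent-1-en-1-yl]oxiran-2-yl}-2-[(triethylsilyl)oxy]but-3-en-1-yl prop-2-enoate | C=C[C@@H](O[Si](CC)(CC)CC)[C@H](OC(=O)C=C)[C@@H]1O[C@H]1/C=C/[C@H](OC(=O)c2ccccc2)[C@@H](C)O[Si](CC)(CC)CC | intermediate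
13 | (5R,6R)-6-{(2R,3S)-3-[(1E,3S,4R)-3-(benzoyloxy)-4-[(triethylsilyl)oxy]pent-1-en-1-yl]oxiran-2-yl}-5-[(triethylsilyl)oxy]-5,6-dihydro-2H-pyran-2-one | O=C1C=C[C@@H](O[Si](CC)(CC)CC)[C@H](O1)[C@@H]2O[C@H]2/C=C/[C@H](OC(=O)c3ccccc3)[C@@H](C)O[Si](CC)(CC)CC | intermediate
14 | (5R,6S)-6-{(2R,3S)-3-[(1E,3S,4R)-3-(benzoyloxy)-4-hydroxypent-1-en-1-yl]oxiran-2-yl}-5-hydroxy-5,6-dihydro-2H-pyran-2-one (5-hydroxyl cis to the side chain) | O=C1C=C[C@@H](O)[C@H](O1)[C@@H]2O[C@H]2/C=C/[C@H](OC(=O)c3ccccc3)[C@@H](C)O | intermediate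
15 | (1E,3S,4R)-4-hydroxy-1-[(2S,3R,3aR,7aR)-3-hydroxy-5-oxo-2,3,3a,7a-tetrahydro-5H-furo[3,2-b]pyran-2-yl]pent-1-en-3-yl benzoate (CNP0140142.1) | C[C@@H](O)[C@H](/C=C/[C@@H]1O[C@@H]2C=CC(=O)O[C@@H]2[C@@H]1O)OC(=O)c1ccccc1 | target

Total step count: 13. Longest linear sequence: 12 steps (steps 1–6, then 8–13); step 7 is the one-step branch.

**Steps most likely to fail**

1. Step 8 (cross-metathesis with a conjugated diene). The catalyst may also engage the internal C8=C9 alkene of 7 (loss of two carbons), react at the silyloxy-flanked vinyl group of 9, or give E/Z mixtures at C6=C7. The fallback replaces the metathesis by a carbonyl addition; it sets out from 6 and comes back at 10. Wittig reaction of 6 with (triphenylphosphoranylidene)acetaldehyde would give (2E,4E,6S,7R)-6-(benzoyloxy)-7-[(triethylsilyl)oxy]octa-2,4-dienal F1. BF3·OEt2-promoted addition of tributyl[(2Z)-3-[(triethylsilyl)oxy]prop-2-en-1-yl]stannane F2 (from allyl triethylsilyl ether, s-BuLi at −78 °C, then Bu3SnCl) through its oxygen-bearing γ-carbon would give the syn adducts: 10 together with (3S,4S,5E,7E,9S,10R)-4-hydroxy-3,10-bis[(triethylsilyl)oxy]undeca-1,5,7-trien-9-yl benzoate F3. Step 9 then acts as a kinetic resolution, because only 10 is matched with the L-(+)-tartrate catalyst; the unreacted alcohol would be removed, at the cost of at most half the material.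

2. Step 13 (key step). The transient C6 alkoxide may add to C3 of the enoate or shift an acyl group before O4 reaches C7; traces of acid may open the oxirane of 14 by O4 with inversion (C7 epimer) before the metal ionises it; and the product's C10 benzoate may ionise slowly. The fallback changes the electrophile from a vinyl oxirane to a vinyl cyclic carbonate; it sets out from 13 and comes back at 15. Pd(PPh3)4 under CO2 (1 atm) should convert 13, with net retention at C7, into (5R,6R)-6-{(4R,5S)-5-[(1E,3S,4R)-3-(benzoyloxy)-4-[(triethylsilyl)oxy]pent-1-en-1-yl]-2-oxo-1,3-dioxolan-4-yl}-5-[(triethylsilyl)oxy]-5,6-dihydro-2H-pyran-2-one F4. Bu4NF/AcOH would then give (5R,6S)-6-{(4R,5S)-5-[(1E,3S,4R)-3-(benzoyloxy)-4-hydroxypent-1-en-1-yl]-2-oxo-1,3-dioxolan-4-yl}-5-hydroxy-5,6-dihydro-2H-pyran-2-one F5, which cannot be opened by acid in the invertive 5-endo mode. Pd(PPh3)4 then ionises the allylic carbonate and O4 closes onto C7 while the leaving group is a weakly basic carbonate that loses CO2, giving 15.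

3. Step 12 (unmasking O4 beside the vinyl oxirane). The freed O4 hydroxyl may open the oxirane prematurely with inversion at C7, fluoride may attack the allylic oxirane carbon, or the benzoate may shift. The fallback changes the order of oxidation and unmasking; it sets out from 10 and comes back at 14. Acryloylation of 10 would give (3R,4R,5E,7E,9S,10R)-9-(benzoyloxy)-3,10-bis[(triethylsilyl)oxy]undeca-1,5,7-trien-4-yl prop-2-enoate F6. Ring-closing metathesis would give (5R,6R)-6-[(1E,3E,5S,6R)-5-(benzoyloxy)-6-[(triethylsilyl)oxy]hepta-1,3-dien-1-yl]-5-[(triethylsilyl)oxy]-5,6-dihydro-2H-pyran-2-one F7. Bu4NF/AcOH, now with no oxirane present, would give (5R,6R)-6-[(1E,3E,5S,6R)-5-(benzoyloxy)-6-hydroxyhepta-1,3-dien-1-yl]-5-hydroxy-5,6-dihydro-2H-pyran-2-one F8. Epoxidation with VO(acac)2 and tBuOOH, directed by the free homoallylic O4 hydroxyl, would then put the oxirane on C6=C7 under neutral conditions to give 14 for step 13; the C8=C9 alkene, although homoallylic to O11, is deactivated by the C10 benzoate and should react more slowly. Facial control in this variant rests on the substrate alone and is less secure than in step 9, which is why it is the fallback and not the route.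

**Further compounds**
F1 | step 8 | (2E,4E,6S,7R)-6-(benzoyloxy)-7-[(triethylsilyl)oxy]octa-2,4-dienal | C[C@@H](O[Si](CC)(CC)CC)[C@H](/C=C/C=C/C=O)OC(=O)c1ccccc1
F2 | step 8 | tributyl[(2Z)-3-[(triethylsilyl)oxy]prop-2-en-1-yl]stannane | CCCC[Sn](CCCC)(CCCC)C/C=C\O[Si](CC)(CC)CC
F3 | step 8 | (3S,4S,5E,7E,9S,10R)-4-hydroxy-3,10-bis[(triethylsilyl)oxy]undeca-1,5,7-trien-9-yl benzoate | C=C[C@H](O[Si](CC)(CC)CC)[C@@H](O)/C=C/C=C/[C@H](OC(=O)c1ccccc1)[C@@H](C)O[Si](CC)(CC)CC
F4 | step 13 | (5R,6R)-6-{(4R,5S)-5-[(1E,3S,4R)-3-(benzoyloxy)-4-[(triethylsilyl)oxy]pent-1-en-1-yl]-2-oxo-1,3-dioxolan-4-yl}-5-[(triethylsilyl)oxy]-5,6-dihydro-2H-pyran-2-one | O=C1C=C[C@@H](O[Si](CC)(CC)CC)[C@H](O1)[C@@H]2OC(=O)O[C@H]2/C=C/[C@H](OC(=O)c3ccccc3)[C@@H](C)O[Si](CC)(CC)CC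
F5 | step 13 | (5R,6S)-6-{(4R,5S)-5-[(1E,3S,4R)-3-(benzoyloxy)-4-hydroxypent-1-en-1-yl]-2-oxo-1,3-dioxolan-4-yl}-5-hydroxy-5,6-dihydro-2H-pyran-2-one | O=C1C=C[C@@H](O)[C@H](O1)[C@@H]2OC(=O)O[C@H]2/C=C/[C@H](OC(=O)c3ccccc3)[C@@H](C)O
F6 | step 12 | (3R,4R,5E,7E,9S,10R)-9-(benzoyloxy)-3,10-bis[(triethylsilyl)oxy]undeca-1,5,7-trien-4-yl prop-2-enoate | C=C[C@@H](O[Si](CC)(CC)CC)[C@H](OC(=O)C=C)/C=C/C=C/[C@H](OC(=O)c1ccccc1)[C@@H](C)O[Si](CC)(CC)CC
F7 | step 12 | (5R,6R)-6-[(1E,3E,5S,6R)-5-(benzoyloxy)-6-[(triethylsilyl)oxy]hepta-1,3-dien-1-yl]-5-[(triethylsilyl)oxy]-5,6-dihydro-2H-pyran-2-one | O=C1C=C[C@@H](O[Si](CC)(CC)CC)[C@H](O1)/C=C/C=C/[C@H](OC(=O)c2ccccc2)[C@@H](C)O[Si](CC)(CC)CC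
F8 | step 12 | (5R,6R)-6-[(1E,3E,5S,6R)-5-(benzoyloxy)-6-hydroxyhepta-1,3-dien-1-yl]-5-hydroxy-5,6-dihydro-2H-pyran-2-one | O=C1C=C[C@@H](O)[C@H](O1)/C=C/C=C/[C@H](OC(=O)c2ccccc2)[C@@H](C)O
A1 | direct plan | cis-2,5-bis(hydroxymethyl)-2,5-dihydrofuran (meso) | OC[C@H]1O[C@@H](CO)C=C1
A2 | direct plan | (2S,3S,3aR,7aR)-2-{[tert-butyl(diphenyl)silyl]oxymethyl}-3-hydroxy-2,3,3a,7a-tetrahydro-5H-furo[3,2-b]pyran-5-one | CC(C)(C)[Si](c1ccccc1)(c1ccccc1)OC[C@@H]1O[C@@H]2C=CC(=O)O[C@@H]2[C@H]1O
A3 | direct plan | (2S,3R,3aS,7aR)-3-[tert-butyl(dimethyl)silyl]oxy-2-ethenyl-2,3,3a,7a-tetrahydro-5H-furo[3,2-b]pyran-5-one | C=C[C@@H]1O[C@@H]2C=CC(=O)O[C@@H]2[C@@H]1O[Si](C)(C)C(C)(C)C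
A4 | direct plan | (3S,4R)-4-hydroxypent-1-en-3-yl benzoate | C=C[C@H](OC(=O)c1ccccc1)[C@H](O)C
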